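## Retrosynthetic overview

- Target 14 is (2R)-5,7,4'-trihydroxy-6,3',5'-triprenylflavanone. The last step removes three MOM groups from 13.
- Ring C is cut at C2–C3 and at O1–C8a. This gives aldehyde 11, which brings both C2 and O1, and enol silane 8 of a 2-fluoroaryl methyl ketone, which brings C3, C4 and ring A.
- Enabling feature: ring C is a benzo-fused 2,3-dihydro-4-pyranone whose O1–C8a=C4a–C4(=O)–C3 array is a vinylogous ester. C8a lies ortho to the C4 carbonyl and meta to O5 and O7. The unit C3=C4(OSiMe3)–C4a=C8a–F of 8 is therefore a Danishefsky-type diene hidden in ring A.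
- Rings A and B are bought as arenes (1 and 9). All prenyl groups go on before the union: directed lithiation for C6, twofold Stille coupling for C3'/C5'. Ring C is the only ring formed, in step 7, and the position of fluorine fixes 6-prenyl over 8-prenyl.

Key step: step 7

Assumption: the stereocentre of the given SMILES is read as 2R (O1 > C1' > C3 > H), and flavanone numbering is used throughout. The facial sense of the catalyst in step 7 is carried over from its behaviour with simple aromatic aldehydes; both catalyst enantiomers are available from tryptophan.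

## Route

Step 1
Reactants: 1 5-fluorobenzene-1,3-diol
Product: 2 1-fluoro-3,5-bis(methoxymethoxy)benzene
Conditions: MOMCl (2.5 equiv), i-Pr2NEt (3 equiv), CH2Cl2, 0 °C → rt
Reagents that add atoms: chloromethyl methyl ether (MOMCl), COCCl
Why: Williamson-type O-alkylation of both phenols gives MOM acetals that withstand organolithiums and fluoride and serve as directing groups in steps 2 and 3.

Step 2
Reactants: 2 1-fluoro-3,5-bis(methoxymethoxy)benzene
Product: 4 5-fluoro-1,3-bis(methoxymethoxy)-2-(3-methylbut-2-en-1-yl)benzene, via aryllithium 3 (not isolated)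
Conditions: n-BuLi (1.1 equiv), THF, −40 → −10 °C; then CuBr·SMe2 (10 mol%), prenyl bromide (1.2 equiv), −40 → 0 °C
Reagents that add atoms: prenyl bromide (1-bromo-3-methylbut-2-ene), CC(C)=CCBr
Why: Directed ortho-metalation with n-BuLi and no strong donor additive is steered by coordination to the carbon flanked by both MOM-oxy groups (para to fluorine, so LiF loss is impossible), and copper-catalysed SN2 allylation places the future C6 prenyl group.

Step 3
Reactants: 4 5-fluoro-1,3-bis(methoxymethoxy)-2-(3-methylbut-2-en-1-yl)benzene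
Product: 6 1-[6-fluoro-2,4-bis(methoxymethoxy)-3-(3-methylbut-2-en-1-yl)phenyl]ethan-1-one, via aryllithium 5 (not isolated)
Conditions: n-BuLi (1.1 equiv), TMEDA, THF, −78 °C; then MeC(O)N(OMe)Me (1.3 equiv), −78 → −20 °C; then H2O
Reagents that add atoms: N-methoxy-N-methylacetamide, CC(=O)N(C)OC
Why: In this second directed ortho-metalation and Weinreb ketone synthesis, the two remaining ring C–H positions of 4 are equivalent and each is flanked by F and OMOM, so one aryllithium forms, it keeps its fluorine at −78 °C, and the chelated tetrahedral adduct prevents over-addition.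

Step 4
Reactants: 6 1-[6-fluoro-2,4-bis(methoxymethoxy)-3-(3-methylbut-2-en-1-yl)phenyl]ethan-1-one
Product: 8 ({1-[6-fluoro-2,4-bis(methoxymethoxy)-3-(3-methylbut-2-en-1-yl)phenyl]ethenyl}oxy)trimethylsilane, via lithium enolate 7 (not isolated)
Conditions: LiHMDS (1.1 equiv), THF, −78 °C; then TMSCl (1.3 equiv), −78 → 0 °C; pentane, filtration
Reagents that add atoms: chlorotrimethylsilane (TMSCl), C[Si](C)(C)Cl
Why: Kinetic enolisation at the only enolisable position (the methyl group) and O-silylation give the enol silane well below any temperature at which the amide base could attack the C–F carbon.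

Step 5
Reactants: 9 3,5-dibromo-4-hydroxybenzaldehyde
Product: 10 3,5-dibromo-4-(methoxymethoxy)benzaldehyde
Conditions: MOMCl (1.5 equiv), i-Pr2NEt (2 equiv), CH2Cl2, 0 °C → rt
Reagents that add atoms: chloromethyl methyl ether (MOMCl), COCCl
Why: Williamson-type O-alkylation of the acidic phenol masks it, so that no phenoxide deactivates the aldehyde later.

Step 6
Reactants: 10 3,5-dibromo-4-(methoxymethoxy)benzaldehyde
Product: 11 4-(methoxymethoxy)-3,5-bis(3-methylbut-2-en-1-yl)benzaldehyde
Conditions: Bu3SnCH2CH=CMe2 (2.4 equiv), Pd(PPh3)4 (5 mol%), DMF, 90 °C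
Reagents that add atoms: tributyl(3-methylbut-2-en-1-yl)stannane, CCCC[Sn](CCCC)(CCCC)CC=C(C)C
Why: In this twofold Stille coupling, zerovalent palladium inserts readily into the C–Br bonds of the electron-poor ring, the stannane transfers its unsubstituted terminus to give linear prenyl groups, and the aldehyde and MOM ether tolerate the neutral conditions.

Step 7
Reactants: 8 ({1-[6-fluoro-2,4-bis(methoxymethoxy)-3-(3-methylbut-2-en-1-yl)phenyl]ethenyl}oxy)trimethylsilane; 11 4-(methoxymethoxy)-3,5-bis(3-methylbut-2-en-1-yl)benzaldehyde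
Product: 13 (2R)-5,7-bis(methoxymethoxy)-2-[4-(methoxymethoxy)-3,5-bis(3-methylbut-2-en-1-yl)phenyl]-6-(3-methylbut-2-en-1-yl)-2,3-dihydro-4H-chromen-4-one, via silyl aldol ether 12 (not isolated)
Conditions: 8 (1.2 equiv), 11, (4S)-2-butyl-4-(1H-indol-3-ylmethyl)-3-tosyl-1,3,2-oxazaborolidin-5-one (20 mol%), EtCN, −78 °C; then, same flask, [Bu4N][Ph3SiF2] (40 mol%), −78 → 0 °C; pH 7 buffer at 0 °C
Reagents that add atoms: none
Why: Proposed new method: the boron Lewis acid binds aldehyde 11 and enol silane 8 adds through an open Mukaiyama transition state with silyl transfer (C2–C3 bond, silyl ether 12), then substoichiometric fluoride turns the O–SiMe3 group into a silicate/alkoxide that attacks C8a, and the Meisenheimer-type enolate expels fluoride (O1–C8a bond), which attacks the next O–SiMe3 group, so that volatile Me3SiF is the only by-product. The closest known reaction types are the oxazaborolidinone-catalysed aldol–dihydropyranone annulation of Danishefsky's diene (Mukaiyama aldol, then closure with loss of the group on the diene terminus), the fluoride-catalysed etherification of activated aryl fluorides with silyl ethers, and the closure of 1-(2-fluoroaryl)-1,3-dicarbonyl compounds to chromones; new here are an arene C=C–F unit as diene terminus and the fluoride relay. Ring C closes by a 6-endo-trig addition–elimination, because the C4a=C8a bond that takes up the electrons lies inside the new ring. The only stereocentre, C2, is set in the aldol stage by the catalyst, whose indole should shield the Si face of the bound formyl group so that 8 adds to the Re face (R), and the C2–O bond is never broken afterwards. Ring closure must outrun retro-aldol cleavage and E1cB loss of the oxygen, which is secured by the six-membered transition state, the small transient amount of alkoxide, the low temperature and the two MOM-oxy groups that sit meta to C8a and so do not donate into the carbon under attack. Regiochemistry (6-prenyl, not 8-prenyl) is fixed because only C8a carries a leaving group.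

Step 8
Reactants: 13 (2R)-5,7-bis(methoxymethoxy)-2-[4-(methoxymethoxy)-3,5-bis(3-methylbut-2-en-1-yl)phenyl]-6-(3-methylbut-2-en-1-yl)-2,3-dihydro-4H-chromen-4-one
Product: 14 (2R)-5,7-dihydroxy-2-[4-hydroxy-3,5-bis(3-methylbut-2-en-1-yl)phenyl]-6-(3-methylbut-2-en-1-yl)-2,3-dihydro-4H-chromen-4-one
Conditions: HCl (3 M aq), MeOH, 45 °C; work-up at pH 5–6
Reagents that add atoms: none
Why: Acid-catalysed acetal solvolysis (MOM cleavage by transacetalisation to methanol) frees the three phenols without touching C2, and the acidic medium avoids the base-induced opening of ring C that would racemise a 4'-hydroxyflavanone.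

## Compound list

1 | 5-fluorobenzene-1,3-diol | Oc1cc(O)cc(F)c1 | starting material
2 | 1-fluoro-3,5-bis(methoxymethoxy)benzene | COCOc1cc(F)cc(OCOC)c1 | intermediate
3 | [4-fluoro-2,6-bis(methoxymethoxy)phenyl]lithium | [Li]c1c(OCOC)cc(F)cc1OCOC | intermediate
4 | 5-fluoro-1,3-bis(methoxymethoxy)-2-(3-methylbut-2-en-1-yl)benzene | COCOc1cc(F)cc(OCOC)c1CC=C(C)C | intermediate
5 | [6-fluoro-2,4-bis(methoxymethoxy)-3-(3-methylbut-2-en-1-yl)phenyl]lithium | [Li]c1c(F)cc(OCOC)c(CC=C(C)C)c1OCOC | intermediate
6 | 1-[6-fluoro-2,4-bis(methoxymethoxy)-3-(3-methylbut-2-en-1-yl)phenyl]ethan-1-one | CC(=O)c1c(F)cc(OCOC)c(CC=C(C)C)c1OCOC | intermediate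
7 | lithium enolate of 6 | [Li]OC(=C)c1c(F)cc(OCOC)c(CC=C(C)C)c1OCOC | intermediate
8 | ({1-[6-fluoro-2,4-bis(methoxymethoxy)-3-(3-methylbut-2-en-1-yl)phenyl]ethenyl}oxy)trimethylsilane | C=C(O[Si](C)(C)C)c1c(F)cc(OCOC)c(CC=C(C)C)c1OCOC | intermediate
9 | 3,5-dibromo-4-hydroxybenzaldehyde | O=Cc1cc(Br)c(O)c(Br)c1 | starting material
10 | 3,5-dibromo-4-(methoxymethoxy)benzaldehyde | COCOc1c(Br)cc(C=O)cc1Br | intermediate
11 | 4-(methoxymethoxy)-3,5-bis(3-methylbut-2-en-1-yl)benzaldehyde | COCOc1c(CC=C(C)C)cc(C=O)cc1CC=C(C)C | intermediate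
12 | (3R)-1-[6-fluoro-2,4-bis(methoxymethoxy)-3-(3-methylbut-2-en-1-yl)phenyl]-3-[4-(methoxymethoxy)-3,5-bis(3-methylbut-2-en-1-yl)phenyl]-3-[(trimethylsilyl)oxy]propan-1-one | CC(C)=CCc1cc([C@H](O[Si](C)(C)C)CC(=O)c2c(F)cc(OCOC)c(CC=C(C)C)c2OCOC)cc(CC=C(C)C)c1OCOC | intermediate
13 | (2R)-5,7-bis(methoxymethoxy)-2-[4-(methoxymethoxy)-3,5-bis(3-methylbut-2-en-1-yl)phenyl]-6-(3-methylbut-2-en-1-yl)-2,3-dihydro-4H-chromen-4-one | CC(C)=CCc1cc([C@H]2CC(=O)c3c(cc(OCOC)c(CC=C(C)C)c3OCOC)O2)cc(CC=C(C)C)c1OCOC | intermediate
14 | (2R)-5,7-dihydroxy-2-[4-hydroxy-3,5-bis(3-methylbut-2-en-1-yl)phenyl]-6-(3-methylbut-2-en-1-yl)-2,3-dihydro-4H-chromen-4-one | CC(C)=CCc1cc([C@H]2CC(=O)c3c(cc(O)c(CC=C(C)C)c3O)O2)cc(CC=C(C)C)c1O | target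

## Step count and risks

Total step count: 8.
Longest linear sequence: 6 steps (steps 1, 2, 3, 4, 7, 8).

**1) Step 7.**
- What may go wrong:
  - Retro-aldol equilibration of the transient alkoxide could erode the enantiomeric purity, as could base-induced opening of ring C of the product.
  - β-Elimination of the oxygen could lead to a fluorochalcone that cannot cyclise.
  - The di-ortho-substituted enol silane could add slowly or with poor facial selectivity.
- Approach of the fallback: it uses known chemistry, never passes through a β-alkoxy ketone, and makes the aryl–C2 bond instead. It sets out from ketone 6.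
- Chromone partner: Claisen formylation of 6 with ethyl formate and NaH in THF gives 3-[6-fluoro-2,4-bis(methoxymethoxy)-3-prenylphenyl]-3-oxopropanal F1. On warming, the sodium enolate of F1 closes onto the C–F carbon (intramolecular O-arylation of a 1-(2-fluoroaryl)-1,3-dicarbonyl compound). This gives 5,7-bis(methoxymethoxy)-6-prenylchromone F2.
- Aryl partner, from commercial 4-bromophenol:
  - ortho,ortho'-C-prenylation of the sodium phenoxide with prenyl bromide in toluene gives 4-bromo-2,6-diprenylphenol F3.
  - NaH/MOMCl gives its MOM ether F4.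
  - Bromine–lithium exchange with n-BuLi at −78 °C gives the aryllithium F5.
  - B(OiPr)3 followed by water gives the boronic acid F6.
- Union: rhodium-catalysed asymmetric 1,4-addition of F6 to F2 uses [Rh(OH)(cod)]2 and an electron-poor chiral bisphosphine of the MeO-BIPHEP family in toluene at rt to 40 °C. The ligand enantiomer is chosen for aryl delivery to the face that gives 2R. The fallback comes back to the route at 13.

**2) Step 2.**
- What may go wrong: lithiation could occur next to fluorine instead of between the two MOM-oxy groups, followed by loss of LiF to an aryne and decomposition.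
- Fallback: it fixes the site with a halogen and sets out from 1.
  - Iodination with I2 and NaHCO3 in water at 0 °C goes to the carbon between the two hydroxyl groups (para to fluorine). This gives 5-fluoro-2-iodobenzene-1,3-diol F7.
  - MOMCl/i-Pr2NEt gives 5-fluoro-2-iodo-1,3-bis(methoxymethoxy)benzene F8.
  - Iodine–lithium exchange with n-BuLi in THF at −78 °C gives the aryllithium regiospecifically.
- The fallback comes back to the route at 3, which is prenylated as in step 2.

**3) Step 8.**
- What may go wrong:
  - Acid could close the ortho-prenylphenol units to chromans.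
  - HCl or methanol could add to the prenyl double bonds.
  - Reversible opening of ring C could cause partial racemisation once the 4'-hydroxyl group is free.
- Fallback: it replaces Brønsted-acid solvolysis by a non-acidic silylative acetal transfer and sets out from 13.
  - TMSOTf and 2,2'-bipyridyl in CH2Cl2 at 0 °C move each methoxymethyl group onto the bipyridyl nitrogen.
  - The aryl oxygens are left as the tris(trimethylsilyl) ether of the target F9.
  - F9 is hydrolysed with water at neutral pH and rt.
- The fallback comes back to the route at 14.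

## Further compounds

F1 | step 7 | 3-[6-fluoro-2,4-bis(methoxymethoxy)-3-(3-methylbut-2-en-1-yl)phenyl]-3-oxopropanal | O=CCC(=O)c1c(F)cc(OCOC)c(CC=C(C)C)c1OCOC
F2 | step 7 | 5,7-bis(methoxymethoxy)-6-(3-methylbut-2-en-1-yl)-4H-chromen-4-one | O=c1ccoc2cc(OCOC)c(CC=C(C)C)c(OCOC)c12
F3 | step 7 | 4-bromo-2,6-bis(3-methylbut-2-en-1-yl)phenol | Oc1c(CC=C(C)C)cc(Br)cc1CC=C(C)C
F4 | step 7 | 5-bromo-2-(methoxymethoxy)-1,3-bis(3-methylbut-2-en-1-yl)benzene | COCOc1c(CC=C(C)C)cc(Br)cc1CC=C(C)C
F5 | step 7 | [4-(methoxymethoxy)-3,5-bis(3-methylbut-2-en-1-yl)phenyl]lithium | [Li]c1cc(CC=C(C)C)c(OCOC)c(CC=C(C)C)c1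
F6 | step 7 | [4-(methoxymethoxy)-3,5-bis(3-methylbut-2-en-1-yl)phenyl]boronic acid | OB(O)c1cc(CC=C(C)C)c(OCOC)c(CC=C(C)C)c1
F7 | step 2 | 5-fluoro-2-iodobenzene-1,3-diol | Oc1cc(F)cc(O)c1I
F8 | step 2 | 5-fluoro-2-iodo-1,3-bis(methoxymethoxy)benzene | COCOc1cc(F)cc(OCOC)c1I
F9 | step 8 | (2R)-6-(3-methylbut-2-en-1-yl)-2-{3,5-bis(3-methylbut-2-en-1-yl)-4-[(trimethylsilyl)oxy]phenyl}-5,7-bis[(trimethylsilyl)oxy]-2,3-dihydro-4H-chromen-4-one | CC(C)=CCc1cc([C@H]2CC(=O)c3c(cc(O[Si](C)(C)C)c(CC=C(C)C)c3O[Si](C)(C)C)O2)cc(CC=C(C)C)c1O[Si](C)(C)C
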